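The constants used here are invented; what happens was integrated by code.

The thing to watch in this run is the leftover: how much substrate still stands in your flask at the end, and whether waiting would use it.

substrate 0.20 M; partner 0.240 M (fed, over 40 s); time 4.0 h

    substrate + partner → product (k1 = 0.064 /M/min)
    partner → decomposed reagent (k2 = 0.26 /min)
    substrate + partner + product → 2 product (k3 = 5.6 /M²/min)

- the reaction counts as stopped when no species that holds the substrate changes by six tenths of a point or more over the second half of the time
- run time (flask): 4.0 h

1. which holds at 4.0 h: what has brought the reaction to rest, or that it has not come to rest (all of the substrate has reacted / it is still moving / the partner has run out first)
2. product at 4.0 h, in percent of the substrate charged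
3. amount of product if the flask were left three thousand times as long, in percent of the substrate charged

Turn two constants into times at the charge. The partner decomposes with a half-life of 2.7 min, whether or not substrate is present. The substrate, by the first step alone with the whole partner charge counted as present, has a half-life of 0.75 h, much longer than the partner's. The feed of 40 s is shorter than the partner's half-life, so I count the charge as there at once. The partner's half-life over the substrate's is 5.91%. Call it the dose: roughly the share of the substrate that the first step takes during the partner's lifetime.

The autocatalytic step adds to the dose. With product at 0.0118 M, its rate over the first step's is 1.03, so it climbs from zero to about level. I therefore commit to a product between 5.91% and 11.8%. The run lasts 90.0 partner half-lives, so I expect no further gain from waiting.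

The forecast says the partner has run out first, with 8.7% of product at the asked time and 8.7% in the long stay, “leaving the substrate stranded and the product fixed from then on”. Its figure lies inside my range.

The simulation agrees: the partner has run out first, with 8.67% of product and 8.67% in the long stay.

In this flask the partner, the limiting reagent although charged at 1.20 equivalents, stands at 0% of its charge after 4.00 h, and 91.3% of the charged substrate remains. The autocatalytic step's net turnover in this flask up to that time is 3.40% of the substrate charged. Now take the neighbour with 0.14 M of partner, or 0.700 equiv. Its dose is 3.45%, so the same range runs from there up to 6.90%. After 4.00 h that neighbour holds 0% of its partner charge, 96% of its substrate charge and 4.24% of product.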